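The north-west run ends with target at 13 % and the west run with 10 %, both after 120 s, and from these two readings you can reach three new flasks by hand.

| flask | starting material | solid reagent | remark | time |
|---|---|---|---|---|
| north-west | 1.3 M | 1.9 M | run made earlier |  |
| west | 2.8 M | 1.9 M | run made earlier |  |
| ash | 1.9 M | 1.90 M |  | 2.0 min |
| oak | 1.9 M | 1.90 M |  | 5.0 min |
| larch | 1.9 M | 1.90 M |  | 12 min |

| run | time / s | tautomer / % | target / % | starting material / % | isomer of the product / % |
|---|---|---|---|---|---|
| north-west | 10.0 | 0 | 0 | 99 | 0 |
| north-west | 20.0 | 2 | 2 | 96 | 7 |
| north-west | 30.0 | 1 | 2 | 94 | 8 |
| north-west | 60.0 | 3 | 5 | 80 | 14 |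
| north-west | 120 | 0 | 13 | 65 | 22 |
| west | 25.0 | 0 | 3 | 91 | 6 |
| west | 50.0 | 1 | 2 | 84 | 13 |
| west | 80.0 | 0 | 7 | 74 | 14 |
| west | 90.0 | 1 | 9 | 75 | 17 |
| west | 120 | 0 | 10 | 71 | 15 |

(standard deviation of a reading: 1.5 percentage points)

- solid reagent is a solid; its amount is given per volume of the solution
- on the list of suspects stand: starting material + partner <-> isomer of the product; partner + tautomer -> target; solid reagent <-> partner; starting material <-> tautomer
- at the start none of the solid reagent is in solution

1. which of these there is most of at the end, counted by the starting material in it, ash (isomer of the product / target / tautomer / starting material)
2. which of these there is most of at the end, counted by the starting material in it, oak (isomer of the product / target / tautomer / starting material)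
3. which of these there is most of at the end, counted by the starting material in it, larch (isomer of the product / target / tautomer / starting material)
4. how much there is at the end of the one of these that leads, in percent of the starting material charged: ash
5. how much there is at the end of the one of these that leads, in percent of the starting material charged: oak
6. how much there is at the end of the one of these that leads, in percent of the starting material charged: larch

Tautomer reads near zero, so take starting material plus isomer as one pool, whatever target has not claimed. Each run then gives a decay constant for that pool, and the two agree within their scatter. Averaging them gives the pool life, 16.4 min: the time in which the pool falls by a factor e, treated as pseudo-first-order.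

Now chain it. Target should stand at 11.5 % in ash, 26.3 % in oak and 52.0 % in larch. The last readings put starting material at 78.6 % of the pool, so my starting material is 69.6 % in ash, 57.9 % in oak and 37.7 % in larch. Starting material leads the first two, target the third.

The weak link is the constant life, read over 120 s and stretched to 12 min. Solid reagent is charged equal to starting material, and each target or isomer takes one partner, so once the solid has dissolved, c(partner) equals c(starting material) plus c(tautomer), and tautomer reads near zero. If the decay constant follows c(partner), it falls to 0.543 of its ash value by the end of larch. Averaging that fall over the stretch after ash gives larch target 44.8 % against starting material 43.4 %. I keep target ahead in larch, somewhere between that figure and 52.0 %, but the lead may be thin.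

The forecast says starting material at 68 % (64 % to 72 %) for ash, starting material at 52 % (43 % to 59 %) for oak and target at 50 % (38 % to 62 %) for larch, on the grounds that the “starting material plus isomer pool decays at about 0.001 per second”. For oak it stands lower than my 57.9 %.

    starting material + partner ⇌ isomer of the product (K = 0.232 M⁻¹, k = 0.00634 M⁻¹ s⁻¹)
    partner + tautomer → target (k = 0.302 M⁻¹ s⁻¹)
    solid reagent ⇌ partner, rate k3*(cs3 - [partner]) while solid is left; crystals form when [partner] > cs3 (solubility = 1.70 M, k = 0.0259 s⁻¹)
    starting material ⇌ tautomer (K = 0.00440, k = 0.0498 s⁻¹)

The flasks give starting material at 67.4 % in ash, starting material at 56.0 % in oak and target at 52.3 % in larch, inside the forecast's ranges. In oak, tautomer's half-life by its step with partner, 2.9 s at 0.495 min, is far shorter than starting material's 2.3 min by the forward isomer step. Tautomer there is made and used at a ratio of 0.997, standing at 0.240 % at 5.00 min. The pool life reckoned from the larch target comes to 16.2 min, though partner has gone from 1.29 M in ash at 2.00 min to 0.764 M in larch at 12.0 min. Oak left until 20 min, with partner at 0.561 M, reaches target 66.4 %, where the pool life gives 70.5 %.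

The runs were generated by integration with made-up constants; the scatter is artificial.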